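## Retrosynthetic overview

1. Target ⇐ late acylations: C9–OH (tiglic acid), C14–OH (silyl‑protected (2R,3S)-3-hydroxy-2-methylbutanoic acid from an Evans syn‑aldol), C12–OH (acetate); the C15 silyl ether is removed last.
2. Ten‑membered carbocycle (formed last of the two rings) ⇐ C9–C10 Nozaki–Hiyama–Kishi closure of an open‑chain iodo‑aldehyde; C9 is then fixed by oxidation and CBS reduction.
3. Oxirane (formed first, on the open chain) ⇐ Sharpless epoxidation of a (Z)-allylic alcohol; its C4=C5 bond ⇐ Still–Gennari olefination of fragment A (aldehyde, C5–C9 and C11–C13) with fragment B (phosphonate, C1–C4, C10, C14, C15).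
4. Fragment A ⇐ key C7–C11 bond: intermolecular organocatalytic Michael addition of dimethyl malonate to an (E)-5-silyloxypent-2-enal (sets C7); the malonate becomes the 2-(oxymethyl)vinyl unit.
5. Fragment B ⇐ but-3-yn-1-ol via the ynoate, syn‑hydrostannation/iodination (fixes the alkenyl iodide geometry) and alkylation of the Still–Gennari phosphonoacetate.

Assumption: the target is exactly the stereoisomer of the SMILES, (4S,5R,7S,9S) in the ring and (2R,3S) in the hydroxy ester; locants C1–C15 follow germacrane numbering (C7 carries C11–C13, C9 the tiglate, C10 the C14 arm, C4 the C15 arm, C4/C5 the epoxide).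

## Route

Step 1
Reactants: 1 but-3-en-1-ol
Product: 2 (but-3-en-1-yloxy)(tert-butyl)diphenylsilane
Conditions: t-BuPh2SiCl, imidazole, CH2Cl2, 0 °C to rt
Reagents that add atoms: tert-butyl(chloro)diphenylsilane, CC(C)(C)[Si](Cl)(c1ccccc1)c1ccccc1
Why: Standard silylation of a primary alcohol; the robust silyl ether masks the future C5 oxygen.

Step 2
Reactants: 2 (but-3-en-1-yloxy)(tert-butyl)diphenylsilane; 3 (E)-but-2-enal
Product: 4 (2E)-5-{[tert-butyl(diphenyl)silyl]oxy}pent-2-enal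
Conditions: second-generation Grubbs catalyst (3 mol%), 3 (5 equiv), CH2Cl2, 40 °C
Reagents that add atoms: none
Why: Olefin cross‑metathesis of a terminal alkene with an enal is reliably (E)-selective and loses only propene.

Step 3
Reactants: 4 (2E)-5-{[tert-butyl(diphenyl)silyl]oxy}pent-2-enal; 5 dimethyl malonate
Product: 6 dimethyl 2-[(3R)-1-{[tert-butyl(diphenyl)silyl]oxy}-5-oxopentan-3-yl]propanedioate
Conditions: (S)-2-{bis[3,5-bis(trifluoromethyl)phenyl][(trimethylsilyl)oxy]methyl}pyrrolidine (10 mol%), EtOH, 0 °C, 72 h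
Reagents that add atoms: none
Why: Iminium‑ion‑catalysed asymmetric Michael addition forms the C7–C11 bond; the diarylmethyl silyl ether shields one face of the (E)-iminium ion, so malonate adds to the open face and sets C7 (3R here, 7S in the target).

Step 4
Reactants: 6 dimethyl 2-[(3R)-1-{[tert-butyl(diphenyl)silyl]oxy}-5-oxopentan-3-yl]propanedioate
Product: 7 dimethyl 2-[(3R)-1-{[tert-butyl(diphenyl)silyl]oxy}-5,5-dimethoxypentan-3-yl]propanedioate
Conditions: HC(OMe)3, p-TsOH·H2O (5 mol%), MeOH, rt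
Reagents that add atoms: trimethyl orthoformate, COC(OC)OC
Why: Acid‑catalysed acetalisation masks the C9 aldehyde until ring closure; the stereocentre is not alpha to the carbonyl and is untouched.

Step 5
Reactants: 7 dimethyl 2-[(3R)-1-{[tert-butyl(diphenyl)silyl]oxy}-5,5-dimethoxypentan-3-yl]propanedioate
Product: 8 2-[(3R)-1-{[tert-butyl(diphenyl)silyl]oxy}-5,5-dimethoxypentan-3-yl]-3-methoxy-3-oxopropanoic acid (both epimers at the malonate carbon)
Conditions: KOH (1.05 equiv), MeOH/H2O, 0 °C to rt; cold aq. KHSO4 to pH 4, immediate extraction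
Reagents that add atoms: potassium hydroxide, [K+].[OH-]
Why: Mono‑saponification of a malonate stops cleanly at the half ester because the carboxylate deactivates the second ester; the new malonate stereocentre is destroyed in the next step.

Step 6
Reactants: 8 the malonic half ester
Product: 9 methyl (3R)-3-(2-{[tert-butyl(diphenyl)silyl]oxy}ethyl)-5,5-dimethoxy-2-methylidenepentanoate
Conditions: (CH2O)n, Et2NH, THF, reflux
Reagents that add atoms: formaldehyde (as paraformaldehyde), C=O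
Why: Mannich‑type decarboxylative methylenation converts the half ester into the alpha‑methylene ester, installing C13 as the exocyclic methylene.

Step 7
Reactants: 9 the alpha‑methylene ester
Product: 10 (3R)-3-(2-{[tert-butyl(diphenyl)silyl]oxy}ethyl)-5,5-dimethoxy-2-methylidenepentan-1-ol
Conditions: i-Bu2AlH (2.3 equiv), CH2Cl2, −78 °C; aq. KNaC4H4O6 work-up
Reagents that add atoms: none
Why: 1,2-Reduction of the acrylate by the aluminium hydride gives the C12 allylic alcohol; the acetal and silyl ether are inert at −78 °C.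

Step 8
Reactants: 10 the C12 allylic alcohol
Product: 11 tert-butyl{[(3R)-5,5-dimethoxy-3-{3-[(4-methoxyphenyl)methoxy]prop-1-en-2-yl}pentyl]oxy}diphenylsilane
Conditions: NaH, 4-methoxybenzyl chloride, Bu4NI (cat.), THF/DMF, 0 °C to rt
Reagents that add atoms: 4-methoxybenzyl chloride, COc1ccc(CCl)cc1
Why: Williamson etherification under basic conditions (safe for the acetal) protects C12–OH as the 4-methoxybenzyl ether, which is later removed oxidatively.

Step 9
Reactants: 11 the C12 4-methoxybenzyl ether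
Product: 12 (3R)-5,5-dimethoxy-3-{3-[(4-methoxyphenyl)methoxy]prop-1-en-2-yl}pentan-1-ol
Conditions: Bu4NF, THF, rt; chromatography on Et3N-deactivated silica
Reagents that add atoms: none
Why: Fluoride cleaves the silyl ether under basic conditions, so the delta‑hydroxy acetal does not cyclise.

Step 10
Reactants: 12 the C5 alcohol
Product: 13 (3R)-5,5-dimethoxy-3-{3-[(4-methoxyphenyl)methoxy]prop-1-en-2-yl}pentanal (fragment A)
Conditions: Dess–Martin periodinane, pyridine, CH2Cl2, 0 °C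
Reagents that add atoms: none
Why: Buffered Dess–Martin oxidation gives the C5 aldehyde without acid exposure; the stereocentre is beta to the aldehyde and cannot epimerise.

Step 11
Reactants: 14 but-3-yn-1-ol
Product: 15 1-[(but-3-yn-1-yloxy)methyl]-4-methoxybenzene
Conditions: NaH, 4-methoxybenzyl chloride, Bu4NI (cat.), THF/DMF, 0 °C to rt
Reagents that add atoms: 4-methoxybenzyl chloride, COc1ccc(CCl)cc1
Why: Williamson etherification; only the hydroxyl is deprotonated by NaH.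

Step 12
Reactants: 15 the butynyl 4-methoxybenzyl ether
Product: 16 methyl 5-[(4-methoxyphenyl)methoxy]pent-2-ynoate
Conditions: n-BuLi, THF, −78 °C; then ClCO2Me, −78 to 0 °C
Reagents that add atoms: methyl chloroformate, COC(=O)Cl
Why: Acylation of the lithium acetylide gives the ynoate; the ester carbon becomes C14.

Step 13
Reactants: 16 methyl 5-[(4-methoxyphenyl)methoxy]pent-2-ynoate
Product: 18 methyl (2E)-2-iodo-5-[(4-methoxyphenyl)methoxy]pent-2-enoate, via stannyl enoate 17 (not isolated)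
Conditions: Bu3SnH, Pd(PPh3)4 (2 mol%), THF, 0 °C to rt; then I2, CH2Cl2, 0 °C
Reagents that add atoms: iodine, II; tributyltin hydride, CCCC[SnH](CCCC)CCCC (its tin stays only in 17)
Why: Zerovalent‑palladium‑catalysed syn‑hydrostannation of an ynoate puts tin on the alpha carbon and hydrogen on the beta carbon; iododestannylation proceeds with retention, so the iodide is trans to the chain, as needed for the ring (E) C1=C10 bond.

Step 14
Reactants: 18 the (E)-alpha‑iodo enoate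
Product: 19 (2E)-2-iodo-5-[(4-methoxyphenyl)methoxy]pent-2-en-1-ol
Conditions: i-Bu2AlH (2.3 equiv), CH2Cl2, −78 °C
Reagents that add atoms: none
Why: 1,2-Reduction of the enoate to the allylic alcohol (C14–OH); alkenyl iodides survive the aluminium hydride at −78 °C.

Step 15
Reactants: 19 the iodo allylic alcohol
Product: 20 tert-butyl({(2E)-2-iodo-5-[(4-methoxyphenyl)methoxy]pent-2-en-1-yl}oxy)dimethylsilane
Conditions: t-BuMe2SiCl, imidazole, CH2Cl2, rt
Reagents that add atoms: tert-butyl(chloro)dimethylsilane, CC(C)(C)[Si](C)(C)Cl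
Why: Silylation gives C14 an ether that is inert in the later chromium‑mediated ring closure and orthogonal to the benzyl‑type ether.

Step 16
Reactants: 20 the silyl ether
Product: 21 (3E)-5-{[tert-butyl(dimethyl)silyl]oxy}-4-iodopent-3-en-1-ol
Conditions: DDQ, CH2Cl2/pH 7 buffer, 0 °C
Reagents that add atoms: none
Why: Oxidative cleavage of the 4-methoxybenzyl ether (hydride abstraction by the quinone, then hydrolysis) frees the C3 alcohol without touching the silyl ether or the alkenyl iodide.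

Step 17
Reactants: 21 the homoallylic alcohol
Product: 22 tert-butyl{[(2E)-2,5-diiodopent-2-en-1-yl]oxy}dimethylsilane
Conditions: I2, PPh3, imidazole, CH2Cl2, 0 °C
Reagents that add atoms: iodine, II
Why: Appel‑type iodination converts the primary alcohol into the primary iodide by SN2 displacement of the oxyphosphonium.

Step 18
Reactants: 22 the diiodide; 23 methyl 2-[bis(2,2,2-trifluoroethoxy)phosphoryl]acetate
Product: 24 methyl (5E)-2-[bis(2,2,2-trifluoroethoxy)phosphoryl]-7-{[tert-butyl(dimethyl)silyl]oxy}-6-iodohept-5-enoate (racemic at C2; fragment B)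
Conditions: NaH, 23 (1.5 equiv), DMF, 0 °C; then 22, rt to 40 °C
Reagents that add atoms: none
Why: SN2 alkylation of the soft phosphonoacetate anion at the primary alkyl iodide; the alkenyl iodide does not react.

Step 19
Reactants: 25 (4R)-4-benzyl-3-propanoyl-1,3-oxazolidin-2-one; 26 acetaldehyde
Product: 27 (4R)-4-benzyl-3-[(2R,3S)-3-hydroxy-2-methylbutanoyl]-1,3-oxazolidin-2-one
Conditions: Bu2BOTf, i-Pr2NEt, CH2Cl2, −78 to 0 °C; then 26, −78 to 0 °C; pH 7 buffer, MeOH, H2O2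
Reagents that add atoms: none
Why: Evans syn‑aldol: the (Z)-boron enolate reacts through a closed chair transition state on the face opposite the benzyl group, giving the (2R,3S) syn adduct from the (R)-auxiliary.

Step 20
Reactants: 27 the syn‑aldol adduct
Product: 28 (4R)-4-benzyl-3-[(2R,3S)-3-{[tert-butyl(dimethyl)silyl]oxy}-2-methylbutanoyl]-1,3-oxazolidin-2-one
Conditions: t-BuMe2SiOTf, 2,6-lutidine, CH2Cl2, −78 to 0 °C
Reagents that add atoms: tert-butyldimethylsilyl triflate, CC(C)(C)[Si](C)(C)OS(=O)(=O)C(F)(F)F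
Why: Silylation of the secondary alcohol prevents retro‑aldol and self‑acylation in the later esterification.

Step 21
Reactants: 28 the silylated imide
Product: 29 (2R,3S)-3-{[tert-butyl(dimethyl)silyl]oxy}-2-methylbutanoic acid
Conditions: LiOH, H2O2, THF/H2O, 0 °C; Na2SO3; aq. HCl to pH 3
Reagents that add atoms: hydrogen peroxide (as LiOOH), OO
Why: Hydroperoxide attacks the exocyclic imide carbonyl selectively, releasing the acid without epimerising C2 and returning the auxiliary.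

Step 22
Reactants: 13 fragment A aldehyde; 24 fragment B phosphonate
Product: 30 methyl (2Z,5R)-2-[(3E)-5-{[tert-butyl(dimethyl)silyl]oxy}-4-iodopent-3-en-1-yl]-7,7-dimethoxy-5-{3-[(4-methoxyphenyl)methoxy]prop-1-en-2-yl}hept-2-enoate
Conditions: 24 (1.2 equiv), KN(SiMe3)2, 18-crown-6, THF, −78 °C; then 13, −78 °C
Reagents that add atoms: none
Why: Still–Gennari variant of the Horner–Wadsworth–Emmons reaction: the electron‑poor phosphonate with a dissociated potassium counter‑ion eliminates kinetically to the (Z)-enoate, placing C15 cis to C6 as the epoxide requires.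

Step 23
Reactants: 30 the (Z)-enoate
Product: 31 (2Z,5R)-2-[(3E)-5-{[tert-butyl(dimethyl)silyl]oxy}-4-iodopent-3-en-1-yl]-7,7-dimethoxy-5-{3-[(4-methoxyphenyl)methoxy]prop-1-en-2-yl}hept-2-en-1-ol
Conditions: i-Bu2AlH (2.5 equiv), CH2Cl2, −78 °C
Reagents that add atoms: none
Why: 1,2-Reduction of the enoate gives the C15 allylic alcohol with the double‑bond geometry unchanged.

Step 24
Reactants: 31 the (Z)-allylic alcohol
Product: 32 {(2S,3R)-2-[(3E)-5-{[tert-butyl(dimethyl)silyl]oxy}-4-iodopent-3-en-1-yl]-3-[(2R)-4,4-dimethoxy-2-{3-[(4-methoxyphenyl)methoxy]prop-1-en-2-yl}butyl]oxiran-2-yl}methanol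
Conditions: Ti(Oi-Pr)4 (20 mol%), L-(+)-diethyl tartrate (28 mol%), t-BuOOH (2 equiv, decane), 4 Å MS, CH2Cl2, −20 °C
Reagents that add atoms: tert-butyl hydroperoxide, CC(C)(C)OO
Why: Sharpless asymmetric epoxidation: only the allylic alcohol binds the titanium tartrate, and L-(+)-tartrate delivers oxygen to the same face as in nerol → (2S,3R), giving the (4S,5R) trans‑epoxide by reagent control.

Step 25
Reactants: 32 the epoxy alcohol
Product: 33 tert-butyl({(2S,3R)-2-[(3E)-5-{[tert-butyl(dimethyl)silyl]oxy}-4-iodopent-3-en-1-yl]-3-[(2R)-4,4-dimethoxy-2-{3-[(4-methoxyphenyl)methoxy]prop-1-en-2-yl}butyl]oxiran-2-yl}methoxy)diphenylsilane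
Conditions: t-BuPh2SiCl, imidazole, CH2Cl2, 0 °C to rt
Reagents that add atoms: tert-butyl(chloro)diphenylsilane, CC(C)(C)[Si](Cl)(c1ccccc1)c1ccccc1
Why: Neutral silylation protects C15–OH to the end and avoids Payne rearrangement of the epoxy alcohol.

Step 26
Reactants: 33 the fully protected acetal
Product: 34 (3R)-4-[(2R,3S)-3-({[tert-butyl(diphenyl)silyl]oxy}methyl)-3-[(3E)-5-{[tert-butyl(dimethyl)silyl]oxy}-4-iodopent-3-en-1-yl]oxiran-2-yl]-3-{3-[(4-methoxyphenyl)methoxy]prop-1-en-2-yl}butanal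
Conditions: PPTS (0.2 equiv), acetone/H2O (9:1), rt
Reagents that add atoms: water, O
Why: Mild acid hydrolysis of the dimethyl acetal, the most acid‑labile group present, releases the C9 aldehyde; the epoxide is deactivated by its silyloxymethyl substituent.

Step 27
Reactants: 34 the iodo‑aldehyde
Product: 35 (1(10)E,4S,5R,7S,9RS)-14-{[tert-butyl(dimethyl)silyl]oxy}-15-{[tert-butyl(diphenyl)silyl]oxy}-4,5-epoxy-12-[(4-methoxyphenyl)methoxy]germacra-1(10),11(13)-dien-9-ol (C9 epimers)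
Conditions: CrCl2 (10 equiv), NiCl2 (0.1 equiv), degassed DMSO/THF, rt, syringe-pump addition to 2 mM
Reagents that add atoms: none
Why: Intramolecular Nozaki–Hiyama–Kishi reaction: zerovalent nickel inserts into the C–I bond with retention of geometry, and the alkenylchromium adds chemoselectively to the aldehyde to close the ten‑membered ring; C9 is fixed in the next two steps.

Step 28
Reactants: 35 the macrocyclic allylic alcohol (C9 epimers)
Product: 36 (1(10)E,4S,5R,7R)-14-{[tert-butyl(dimethyl)silyl]oxy}-15-{[tert-butyl(diphenyl)silyl]oxy}-4,5-epoxy-12-[(4-methoxyphenyl)methoxy]germacra-1(10),11(13)-dien-9-one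
Conditions: Dess–Martin periodinane, NaHCO3, CH2Cl2, 0 °C
Reagents that add atoms: none
Why: Oxidation converges both C9 epimers to one enone; C7 is beta to the ketone and is not epimerised (its descriptor changes only through CIP priorities).

Step 29
Reactants: 36 the macrocyclic enone
Product: 37 (1(10)E,4S,5R,7S,9S)-14-{[tert-butyl(dimethyl)silyl]oxy}-15-{[tert-butyl(diphenyl)silyl]oxy}-4,5-epoxy-12-[(4-methoxyphenyl)methoxy]germacra-1(10),11(13)-dien-9-ol
Conditions: (R)-2-methyl-CBS-oxazaborolidine (0.3 equiv), catecholborane (2 equiv), toluene/CH2Cl2, −78 to −40 °C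
Reagents that add atoms: none
Why: Corey–Bakshi–Shibata reduction: with the alpha‑branched alkenyl group as the large substituent, the (R)-catalyst delivers hydride to the face that gives the (9S)-alcohol.

Step 30
Reactants: 37 the (9S)-alcohol; 38 (2E)-2-methylbut-2-enoic acid (tiglic acid)
Product: 39 (1(10)E,4S,5R,7S,9S)-14-{[tert-butyl(dimethyl)silyl]oxy}-15-{[tert-butyl(diphenyl)silyl]oxy}-4,5-epoxy-12-[(4-methoxyphenyl)methoxy]germacra-1(10),11(13)-dien-9-yl (2E)-2-methylbut-2-enoate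
Conditions: 38, 2,4,6-trichlorobenzoyl chloride, Et3N, toluene, rt; then 37, DMAP, rt
Reagents that add atoms: none
Why: Yamaguchi esterification acylates the hindered secondary allylic alcohol with retention at C9; the tiglate is the stable (E) isomer and cannot scramble.

Step 31
Reactants: 39 the tiglate
Product: 40 (1(10)E,4S,5R,7S,9S)-15-{[tert-butyl(diphenyl)silyl]oxy}-4,5-epoxy-14-hydroxy-12-[(4-methoxyphenyl)methoxy]germacra-1(10),11(13)-dien-9-yl (2E)-2-methylbut-2-enoate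
Conditions: HF·pyridine, excess pyridine, THF, 0 °C to rt
Reagents that add atoms: none
Why: Buffered fluoride removes the primary allylic tert-butyldimethylsilyl ether far faster than the tert-butyldiphenylsilyl ether, freeing only C14–OH.

Step 32
Reactants: 40 the C14 alcohol; 29 (2R,3S)-3-{[tert-butyl(dimethyl)silyl]oxy}-2-methylbutanoic acid
Product: 41 (1(10)E,4S,5R,7S,9S)-14-{[(2R,3S)-3-{[tert-butyl(dimethyl)silyl]oxy}-2-methylbutanoyl]oxy}-15-{[tert-butyl(diphenyl)silyl]oxy}-4,5-epoxy-12-[(4-methoxyphenyl)methoxy]germacra-1(10),11(13)-dien-9-yl (2E)-2-methylbut-2-enoate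
Conditions: 29, EDC·HCl, DMAP (0.3 equiv), CH2Cl2, 0 °C to rt
Reagents that add atoms: none
Why: Steglich‑type carbodiimide esterification of the unhindered primary allylic alcohol at low temperature; the silyl ether blocks beta‑elimination and self‑acylation of the acid.

Step 33
Reactants: 41 the C14 ester
Product: 42 (1(10)E,4S,5R,7S,9S)-14-{[(2R,3S)-3-{[tert-butyl(dimethyl)silyl]oxy}-2-methylbutanoyl]oxy}-15-{[tert-butyl(diphenyl)silyl]oxy}-4,5-epoxy-12-hydroxygermacra-1(10),11(13)-dien-9-yl (2E)-2-methylbut-2-enoate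
Conditions: DDQ (1.3 equiv), CH2Cl2/pH 7 buffer, 0 °C
Reagents that add atoms: none
Why: Neutral oxidative removal of the 4-methoxybenzyl ether frees C12–OH and leaves esters, silyl ethers and the epoxide intact.

Step 34
Reactants: 42 the C12 alcohol
Product: 43 (1(10)E,4S,5R,7S,9S)-12-acetoxy-14-{[(2R,3S)-3-{[tert-butyl(dimethyl)silyl]oxy}-2-methylbutanoyl]oxy}-15-{[tert-butyl(diphenyl)silyl]oxy}-4,5-epoxygermacra-1(10),11(13)-dien-9-yl (2E)-2-methylbut-2-enoate
Conditions: Ac2O, pyridine, DMAP (cat.), CH2Cl2, 0 °C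
Reagents that add atoms: acetic anhydride, CC(=O)OC(C)=O
Why: Acetylation of the only free hydroxyl.

Step 35
Reactants: 43 the bis‑silyl ether
Product: 44 CNP0316239.1, (1(10)E,4S,5R,7S,9S)-12-acetoxy-4,5-epoxy-15-hydroxy-14-{[(2R,3S)-3-hydroxy-2-methylbutanoyl]oxy}germacra-1(10),11(13)-dien-9-yl (2E)-2-methylbut-2-enoate
Conditions: Bu4NF, AcOH (1:1, excess), THF, 0 °C to rt
Reagents that add atoms: none
Why: Acetic‑acid‑buffered fluoride removes both silyl ethers while keeping the medium near neutral, which suppresses acyl migration, Payne rearrangement and beta‑elimination.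

## Compound list

1 | but-3-en-1-ol | C=CCCO | starting material
2 | (but-3-en-1-yloxy)(tert-butyl)diphenylsilane | C=CCCO[Si](c1ccccc1)(c1ccccc1)C(C)(C)C | intermediate
3 | (E)-but-2-enal (crotonaldehyde) | C/C=C/C=O | starting material
4 | (2E)-5-{[tert-butyl(diphenyl)silyl]oxy}pent-2-enal | O=C/C=C/CCO[Si](c1ccccc1)(c1ccccc1)C(C)(C)C | intermediate
5 | dimethyl malonate | COC(=O)CC(=O)OC | starting material
6 | dimethyl 2-[(3R)-1-{[tert-butyl(diphenyl)silyl]oxy}-5-oxopentan-3-yl]propanedioate | COC(=O)C(C(=O)OC)[C@H](CCO[Si](c1ccccc1)(c1ccccc1)C(C)(C)C)CC=O | intermediate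
7 | dimethyl 2-[(3R)-1-{[tert-butyl(diphenyl)silyl]oxy}-5,5-dimethoxypentan-3-yl]propanedioate | COC(=O)C(C(=O)OC)[C@H](CCO[Si](c1ccccc1)(c1ccccc1)C(C)(C)C)CC(OC)OC | intermediate
8 | 2-[(3R)-1-{[tert-butyl(diphenyl)silyl]oxy}-5,5-dimethoxypentan-3-yl]-3-methoxy-3-oxopropanoic acid (both epimers at the malonate carbon) | COC(=O)C(C(=O)O)[C@H](CCO[Si](c1ccccc1)(c1ccccc1)C(C)(C)C)CC(OC)OC | intermediate
9 | methyl (3R)-3-(2-{[tert-butyl(diphenyl)silyl]oxy}ethyl)-5,5-dimethoxy-2-methylidenepentanoate | COC(=O)C(=C)[C@H](CCO[Si](c1ccccc1)(c1ccccc1)C(C)(C)C)CC(OC)OC | intermediate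
10 | (3R)-3-(2-{[tert-butyl(diphenyl)silyl]oxy}ethyl)-5,5-dimethoxy-2-methylidenepentan-1-ol | OCC(=C)[C@H](CCO[Si](c1ccccc1)(c1ccccc1)C(C)(C)C)CC(OC)OC | intermediate
11 | tert-butyl{[(3R)-5,5-dimethoxy-3-{3-[(4-methoxyphenyl)methoxy]prop-1-en-2-yl}pentyl]oxy}diphenylsilane | COc1ccc(COCC(=C)[C@H](CCO[Si](c2ccccc2)(c2ccccc2)C(C)(C)C)CC(OC)OC)cc1 | intermediate
12 | (3R)-5,5-dimethoxy-3-{3-[(4-methoxyphenyl)methoxy]prop-1-en-2-yl}pentan-1-ol | COc1ccc(COCC(=C)[C@H](CCO)CC(OC)OC)cc1 | intermediate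
13 | (3R)-5,5-dimethoxy-3-{3-[(4-methoxyphenyl)methoxy]prop-1-en-2-yl}pentanal (fragment A) | COc1ccc(COCC(=C)[C@H](CC=O)CC(OC)OC)cc1 | intermediate
14 | but-3-yn-1-ol | C#CCCO | starting material
15 | 1-[(but-3-yn-1-yloxy)methyl]-4-methoxybenzene | C#CCCOCc1ccc(OC)cc1 | intermediate
16 | methyl 5-[(4-methoxyphenyl)methoxy]pent-2-ynoate | COC(=O)C#CCCOCc1ccc(OC)cc1 | intermediate
17 | methyl (2E)-5-[(4-methoxyphenyl)methoxy]-2-(tributylstannyl)pent-2-enoate | COc1ccc(COCC/C=C(/[Sn](CCCC)(CCCC)CCCC)C(=O)OC)cc1 | intermediate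
18 | methyl (2E)-2-iodo-5-[(4-methoxyphenyl)methoxy]pent-2-enoate | COc1ccc(COCC/C=C(/I)C(=O)OC)cc1 | intermediate
19 | (2E)-2-iodo-5-[(4-methoxyphenyl)methoxy]pent-2-en-1-ol | COc1ccc(COCC/C=C(/I)CO)cc1 | intermediate
20 | tert-butyl({(2E)-2-iodo-5-[(4-methoxyphenyl)methoxy]pent-2-en-1-yl}oxy)dimethylsilane | COc1ccc(COCC/C=C(/I)CO[Si](C)(C)C(C)(C)C)cc1 | intermediate
21 | (3E)-5-{[tert-butyl(dimethyl)silyl]oxy}-4-iodopent-3-en-1-ol | OCC/C=C(/I)CO[Si](C)(C)C(C)(C)C | intermediate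
22 | tert-butyl{[(2E)-2,5-diiodopent-2-en-1-yl]oxy}dimethylsilane | ICC/C=C(/I)CO[Si](C)(C)C(C)(C)C | intermediate
23 | methyl 2-[bis(2,2,2-trifluoroethoxy)phosphoryl]acetate | COC(=O)CP(=O)(OCC(F)(F)F)OCC(F)(F)F | starting material
24 | methyl (5E)-2-[bis(2,2,2-trifluoroethoxy)phosphoryl]-7-{[tert-butyl(dimethyl)silyl]oxy}-6-iodohept-5-enoate (racemic at C2; fragment B) | COC(=O)C(CC/C=C(/I)CO[Si](C)(C)C(C)(C)C)P(=O)(OCC(F)(F)F)OCC(F)(F)F | intermediate
25 | (4R)-4-benzyl-3-propanoyl-1,3-oxazolidin-2-one | CCC(=O)N1[C@H](Cc2ccccc2)COC1=O | starting material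
26 | acetaldehyde | CC=O | starting material
27 | (4R)-4-benzyl-3-[(2R,3S)-3-hydroxy-2-methylbutanoyl]-1,3-oxazolidin-2-one | O=C(N1[C@H](Cc2ccccc2)COC1=O)[C@H](C)[C@H](C)O | intermediate
28 | (4R)-4-benzyl-3-[(2R,3S)-3-{[tert-butyl(dimethyl)silyl]oxy}-2-methylbutanoyl]-1,3-oxazolidin-2-one | O=C(N1[C@H](Cc2ccccc2)COC1=O)[C@H](C)[C@H](C)O[Si](C)(C)C(C)(C)C | intermediate
29 | (2R,3S)-3-{[tert-butyl(dimethyl)silyl]oxy}-2-methylbutanoic acid | OC(=O)[C@H](C)[C@H](C)O[Si](C)(C)C(C)(C)C | intermediate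
30 | methyl (2Z,5R)-2-[(3E)-5-{[tert-butyl(dimethyl)silyl]oxy}-4-iodopent-3-en-1-yl]-7,7-dimethoxy-5-{3-[(4-methoxyphenyl)methoxy]prop-1-en-2-yl}hept-2-enoate | COC(=O)/C(CC/C=C(/I)CO[Si](C)(C)C(C)(C)C)=C\C[C@H](CC(OC)OC)C(=C)COCc1ccc(OC)cc1 | intermediate
31 | (2Z,5R)-2-[(3E)-5-{[tert-butyl(dimethyl)silyl]oxy}-4-iodopent-3-en-1-yl]-7,7-dimethoxy-5-{3-[(4-methoxyphenyl)methoxy]prop-1-en-2-yl}hept-2-en-1-ol | OC/C(CC/C=C(/I)CO[Si](C)(C)C(C)(C)C)=C\C[C@H](CC(OC)OC)C(=C)COCc1ccc(OC)cc1 | intermediate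
32 | {(2S,3R)-2-[(3E)-5-{[tert-butyl(dimethyl)silyl]oxy}-4-iodopent-3-en-1-yl]-3-[(2R)-4,4-dimethoxy-2-{3-[(4-methoxyphenyl)methoxy]prop-1-en-2-yl}butyl]oxiran-2-yl}methanol | OC[C@]1(CC/C=C(/I)CO[Si](C)(C)C(C)(C)C)O[C@@H]1C[C@H](CC(OC)OC)C(=C)COCc2ccc(OC)cc2 | intermediate
33 | tert-butyldiphenylsilyl ether of 32 at the oxiranylmethanol oxygen | CC(C)(C)[Si](c1ccccc1)(c1ccccc1)OC[C@]2(CC/C=C(/I)CO[Si](C)(C)C(C)(C)C)O[C@@H]2C[C@H](CC(OC)OC)C(=C)COCc3ccc(OC)cc3 | intermediate
34 | (3R)-4-[(2R,3S)-3-({[tert-butyl(diphenyl)silyl]oxy}methyl)-3-[(3E)-5-{[tert-butyl(dimethyl)silyl]oxy}-4-iodopent-3-en-1-yl]oxiran-2-yl]-3-{3-[(4-methoxyphenyl)methoxy]prop-1-en-2-yl}butanal | CC(C)(C)[Si](c1ccccc1)(c1ccccc1)OC[C@]2(CC/C=C(/I)CO[Si](C)(C)C(C)(C)C)O[C@@H]2C[C@H](CC=O)C(=C)COCc3ccc(OC)cc3 | intermediate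
35 | (1(10)E,4S,5R,7S,9RS)-14-{[tert-butyl(dimethyl)silyl]oxy}-15-{[tert-butyl(diphenyl)silyl]oxy}-4,5-epoxy-12-[(4-methoxyphenyl)methoxy]germacra-1(10),11(13)-dien-9-ol (C9 epimers) | C=C(COCc3ccc(OC)cc3)[C@H]1CC(O)/C(CO[Si](C)(C)C(C)(C)C)=C/CC[C@@]2(CO[Si](c3ccccc3)(c3ccccc3)C(C)(C)C)O[C@@H]2C1 | intermediate
36 | (1(10)E,4S,5R,7R)-14-{[tert-butyl(dimethyl)silyl]oxy}-15-{[tert-butyl(diphenyl)silyl]oxy}-4,5-epoxy-12-[(4-methoxyphenyl)methoxy]germacra-1(10),11(13)-dien-9-one | C=C(COCc3ccc(OC)cc3)[C@H]1CC(=O)/C(CO[Si](C)(C)C(C)(C)C)=C/CC[C@@]2(CO[Si](c3ccccc3)(c3ccccc3)C(C)(C)C)O[C@@H]2C1 | intermediate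
37 | (1(10)E,4S,5R,7S,9S)-14-{[tert-butyl(dimethyl)silyl]oxy}-15-{[tert-butyl(diphenyl)silyl]oxy}-4,5-epoxy-12-[(4-methoxyphenyl)methoxy]germacra-1(10),11(13)-dien-9-ol | C=C(COCc3ccc(OC)cc3)[C@H]1C[C@H](O)/C(CO[Si](C)(C)C(C)(C)C)=C/CC[C@@]2(CO[Si](c3ccccc3)(c3ccccc3)C(C)(C)C)O[C@@H]2C1 | intermediate
38 | (2E)-2-methylbut-2-enoic acid (tiglic acid) | C/C=C(\C)C(=O)O | starting material
39 | 9-O-tigloyl derivative of 37 | C=C(COCc3ccc(OC)cc3)[C@H]1C[C@H](OC(=O)/C(C)=C/C)/C(CO[Si](C)(C)C(C)(C)C)=C/CC[C@@]2(CO[Si](c3ccccc3)(c3ccccc3)C(C)(C)C)O[C@@H]2C1 | intermediate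
40 | (1(10)E,4S,5R,7S,9S)-15-{[tert-butyl(diphenyl)silyl]oxy}-4,5-epoxy-14-hydroxy-12-[(4-methoxyphenyl)methoxy]germacra-1(10),11(13)-dien-9-yl (2E)-2-methylbut-2-enoate | C=C(COCc3ccc(OC)cc3)[C@H]1C[C@H](OC(=O)/C(C)=C/C)/C(CO)=C/CC[C@@]2(CO[Si](c3ccccc3)(c3ccccc3)C(C)(C)C)O[C@@H]2C1 | intermediate
41 | 14-O-[(2R,3S)-3-{[tert-butyl(dimethyl)silyl]oxy}-2-methylbutanoyl] derivative of 40 | C=C(COCc3ccc(OC)cc3)[C@H]1C[C@H](OC(=O)/C(C)=C/C)/C(COC(=O)[C@H](C)[C@H](C)O[Si](C)(C)C(C)(C)C)=C/CC[C@@]2(CO[Si](c3ccccc3)(c3ccccc3)C(C)(C)C)O[C@@H]2C1 | intermediate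
42 | 12-hydroxy compound (41 without the 4-methoxybenzyl group) | C=C(CO)[C@H]1C[C@H](OC(=O)/C(C)=C/C)/C(COC(=O)[C@H](C)[C@H](C)O[Si](C)(C)C(C)(C)C)=C/CC[C@@]2(CO[Si](c3ccccc3)(c3ccccc3)C(C)(C)C)O[C@@H]2C1 | intermediate
43 | 12-O-acetyl derivative of 42 (C15 and C3' still silylated) | C=C(COC(C)=O)[C@H]1C[C@H](OC(=O)/C(C)=C/C)/C(COC(=O)[C@H](C)[C@H](C)O[Si](C)(C)C(C)(C)C)=C/CC[C@@]2(CO[Si](c3ccccc3)(c3ccccc3)C(C)(C)C)O[C@@H]2C1 | intermediate
44 | CNP0316239.1, (1(10)E,4S,5R,7S,9S)-12-acetoxy-4,5-epoxy-15-hydroxy-14-{[(2R,3S)-3-hydroxy-2-methylbutanoyl]oxy}germacra-1(10),11(13)-dien-9-yl (2E)-2-methylbut-2-enoate | C=C(COC(C)=O)[C@H]1C[C@H](OC(=O)/C(C)=C/C)/C(COC(=O)[C@H](C)[C@H](C)O)=C/CC[C@@]2(CO)O[C@@H]2C1 | target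

## Step count and risks

Total steps: 35 (fragment A 10, fragment B 8, side‑chain acid 3, union and end game 14).
Longest linear sequence: 24 steps (steps 1–10, then 22–35).

Three steps most likely to fail:

Step 27 (ring closure). A strained ten‑membered (E)-cycloalkene has to form in competition with dimerisation, and the epoxide must survive the chromium salts. The fallback sets out from 34 and avoids the aldehyde addition. Oxidation with NaClO2/NaH2PO4/2-methylbut-2-ene gives the carboxylic acid F2. Coupling with N,O-dimethylhydroxylamine hydrochloride (EDC·HCl, i-Pr2NEt) gives the Weinreb amide F3. Iodine–lithium exchange with t-BuLi (THF/Et2O, −100 °C, high dilution) then closes the ring by intramolecular acylation of the alkenyllithium. This gives enone 36 directly, where the route is rejoined; step 28 is skipped.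

Step 29 (C9 configuration). In a medium ring the conformational bias of the enone can override the oxazaborolidine. The fallback sets out from 36 and uses substrate control followed by inversion. Luche reduction (NaBH4, CeCl3·7H2O, MeOH, −78 °C) attacks the peripheral face. If this gives the 9-epi-alcohol F4, Mitsunobu esterification with 38 (PPh3, diisopropyl azodicarboxylate, toluene, 0 °C) installs the tiglate with inversion at C9. The route is rejoined at 39; step 30 is skipped.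

Step 24 (epoxidation). Allylic alcohols with a cis substituent are the slowest and least selective class in the titanium–tartrate epoxidation. The fallback sets out from 31 and drops the hydroxyl‑directed oxidant. The alcohol is first silylated (t-BuPh2SiCl, imidazole) to the tert-butyldiphenylsilyl ether of the (Z)-allylic alcohol F1. Shi epoxidation of the trisubstituted alkene follows (D-fructose-derived ketone, KHSO5, K2CO3, MeCN/dimethoxymethane/buffer, 0 °C). By the spiro transition‑state model this ketone attacks the face that gives the (4S,5R) epoxide, and the 1,1-disubstituted alkene and the alkenyl iodide are much less reactive. The route is rejoined at 33; step 25 is skipped.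

## Further compounds

F1 | step 24 | tert-butyl{[(2Z,5R)-2-[(3E)-5-{[tert-butyl(dimethyl)silyl]oxy}-4-iodopent-3-en-1-yl]-7,7-dimethoxy-5-{3-[(4-methoxyphenyl)methoxy]prop-1-en-2-yl}hept-2-en-1-yl]oxy}diphenylsilane | CC(C)(C)[Si](c1ccccc1)(c1ccccc1)OC/C(CC/C=C(/I)CO[Si](C)(C)C(C)(C)C)=C\C[C@H](CC(OC)OC)C(=C)COCc1ccc(OC)cc1
F2 | step 27 | (3R)-4-[(2R,3S)-3-({[tert-butyl(diphenyl)silyl]oxy}methyl)-3-[(3E)-5-{[tert-butyl(dimethyl)silyl]oxy}-4-iodopent-3-en-1-yl]oxiran-2-yl]-3-{3-[(4-methoxyphenyl)methoxy]prop-1-en-2-yl}butanoic acid | CC(C)(C)[Si](c1ccccc1)(c1ccccc1)OC[C@]2(CC/C=C(/I)CO[Si](C)(C)C(C)(C)C)O[C@@H]2C[C@H](CC(=O)O)C(=C)COCc3ccc(OC)cc3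
F3 | step 27 | N-methoxy-N-methyl amide of F2 | CC(C)(C)[Si](c1ccccc1)(c1ccccc1)OC[C@]2(CC/C=C(/I)CO[Si](C)(C)C(C)(C)C)O[C@@H]2C[C@H](CC(=O)N(C)OC)C(=C)COCc3ccc(OC)cc3
F4 | step 29 | (1(10)E,4S,5R,7S,9R)-14-{[tert-butyl(dimethyl)silyl]oxy}-15-{[tert-butyl(diphenyl)silyl]oxy}-4,5-epoxy-12-[(4-methoxyphenyl)methoxy]germacra-1(10),11(13)-dien-9-ol | C=C(COCc3ccc(OC)cc3)[C@H]1C[C@@H](O)/C(CO[Si](C)(C)C(C)(C)C)=C/CC[C@@]2(CO[Si](c3ccccc3)(c3ccccc3)C(C)(C)C)O[C@@H]2C1
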